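**Assumptions (one line each):**
- The cyclohexane C4 of the target has the same spatial arrangement as (R)-(+)-limonene, so (R)-limonene supplies C4.
- C4 is too remote to bias C8/C9 in any reaction. Those centres are built relative to each other, and the diastereomer matching C4 is isolated chromatographically.

**Retrosynthesis**
1. Acetylcaespitol ⇒ 6-endo bromoetherification of tertiary alcohol **11** onto its prenyl alkene. This closes the oxane ring and sets C11–Br.
2. **11** ⇐ diol ⇐ Felkin–Anh MeMgBr addition to an α-silyloxy ketone ⇐ α-hydroxy ketone **7**.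
3. **7** comes from a [2,3]-Wittig rearrangement (the key C9–C10 bond) of an α-(1,1-dimethylallyloxy) ketone, made by Rh O–H insertion of a diazoketone.
4. The diazoketone comes from the methyl ketone obtained by ozonolysis of bromochlorinated (R)-limonene. The cyclohexane ring is therefore present from the start, and the oxane ring forms last.

---

**Step 1**
Reactants: **1** (R)-(+)-limonene
Product: **2** (1R,2R,4R)-2-bromo-1-chloro-1-methyl-4-(prop-1-en-2-yl)cyclohexane
Conditions: NBS (1.05 equiv), Et4NCl (3 equiv), CH2Cl2, –30 → 0 °C; chromatographic separation of diastereomers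
Reagents that add atoms: NBS, O=C1CCC(=O)N1Br (Br); Et4NCl, CC[N+](CC)(CC)CC.[Cl-] (Cl)
Why: Bromochlorination (anti addition through a bromonium ion, Cl at the tertiary carbon) occurs on the more electron-rich trisubstituted ring alkene and leaves the isopropenyl group alone. C4 biases the face only modestly, so two trans-diaxial diastereomers form and the (1R,2R,4R) one is separated. In it Br is cis to the C4 substituent and the product sits in the all-equatorial conformer.

**Step 2**
Reactants: **2**
Product: **3** 1-[(1R,3R,4R)-3-bromo-4-chloro-4-methylcyclohexyl]ethan-1-one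
Conditions: O3, CH2Cl2/MeOH, –78 °C; then Me2S
Reagents that add atoms: ozone, [O-][O+]=O (supplies the C=O oxygen)
Why: Ozonolysis cleaves the only remaining alkene to the methyl ketone (C8 carbonyl). The halides survive, and C4 is not epimerised under these neutral conditions.

**Step 3**
Reactants: **3**
Product: **4** 2-diazo-1-[(1R,3R,4R)-3-bromo-4-chloro-4-methylcyclohexyl]ethan-1-one
Conditions: LiHMDS, THF, –78 °C; CF3CO2CH2CF3; then p-ABSA, Et3N, H2O, MeCN, 25 °C
Reagents that add atoms: p-ABSA, CC(=O)Nc1ccc(cc1)S(=O)(=O)N=[N+]=[N-] (supplies N2; the trifluoroacetyl group is removed again)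
Why: Danheiser detrifluoroacetylative diazo transfer. The kinetic lithium enolate forms at CH3 rather than at the hindered ring CH, giving the diazomethyl ketone.

**Step 4**
Reactants: **4**; **5** 2-methylbut-3-en-2-ol
Product: **6** 1-[(1R,3R,4R)-3-bromo-4-chloro-4-methylcyclohexyl]-2-[(2-methylbut-3-en-2-yl)oxy]ethan-1-one
Conditions: Rh2(OAc)4 (1 mol %), **5** (5 equiv), CH2Cl2, 25 → 40 °C
Reagents that add atoms: 2-methylbut-3-en-2-ol, C=CC(C)(C)O
Why: The Rh carbenoid undergoes O–H insertion into the tertiary allylic alcohol (the oxonium ylide is protonated faster than it rearranges). This gives the 1,1-dimethylallyl ether needed for the rearrangement, and no stereocentre is formed.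

**Step 5**
Reactants: **6**
Product: **7** 1-[(1R,3R,4R)-3-bromo-4-chloro-4-methylcyclohexyl]-2-hydroxy-5-methylhex-4-en-1-one (C9 epimer mixture)
Conditions: KHMDS (1.2 equiv), THF, –78 → –20 °C; aq. NH4Cl
Reagents that add atoms: none
Why: [2,3]-Wittig rearrangement. The enolate at the acidic OCH2C=O carbon attacks the vinyl terminus through a five-membered TS, forming C9–C10 and converting the reverse-prenyl ether into the linear prenyl CH2CH=CMe2 group. C9 is created as a ~1:1 epimer pair because C4 is too far away to discriminate.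

**Step 6**
Reactants: **7**
Product: **8** 2-[(tert-butyldimethylsilyl)oxy]-1-[(1R,3R,4R)-3-bromo-4-chloro-4-methylcyclohexyl]-5-methylhex-4-en-1-one
Conditions: TBSCl, imidazole, DMF, 25 °C
Reagents that add atoms: TBSCl, C[Si](C)(C(C)(C)C)Cl
Why: Silylation of the secondary alcohol blocks Mg chelation, so the next addition is under non-chelation (polar Felkin–Anh) control.

**Step 7**
Reactants: **8**
Product: **9** (2S,3S)-3-[(tert-butyldimethylsilyl)oxy]-2-[(1R,3R,4R)-3-bromo-4-chloro-4-methylcyclohexyl]-6-methylhept-5-en-2-ol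
Conditions: MeMgBr (3 equiv), Et2O, –78 → 0 °C; then preparative HPLC
Reagents that add atoms: MeMgBr, C[Mg]Br (CH3)
Why: Polar Felkin–Anh addition (Me attacks anti to the C–OTBS bond, past H) sets C8 relative to C9 as the syn-1,2-diol required by the target. The (9S) epimer gives (8S,9S), which is the target series. The (9R) epimer gives the C4-mismatched (8R,9R) diastereomer, which is removed by HPLC along with minor anti isomers.

**Step 8**
Reactants: **9**
Product: **10** (2S,3S)-2-[(1R,3R,4R)-3-bromo-4-chloro-4-methylcyclohexyl]-6-methylhept-5-ene-2,3-diol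
Conditions: TBAF/AcOH (1:1), THF, 0 → 40 °C
Reagents that add atoms: none
Why: Fluoride desilylation with AcOH buffering. The buffer avoids base-induced dehydrohalogenation, and the equatorial ring halides have no anti β-hydrogens in any case.

**Step 9**
Reactants: **10**
Product: **11** (2S,3S)-2-[(1R,3R,4R)-3-bromo-4-chloro-4-methylcyclohexyl]-2-hydroxy-6-methylhept-5-en-3-yl acetate
Conditions: Ac2O, pyridine, DMAP (cat.), CH2Cl2, 0 → 25 °C
Reagents that add atoms: Ac2O, CC(=O)OC(C)=O (acetyl)
Why: Acylation is selective for the secondary C9–OH over the hindered tertiary C8–OH. It also removes the homoallylic OH that could compete in 5-endo bromoetherification.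

**Step 10**
Reactants: **11**
Product: **12** acetylcaespitol, (2S,3S,5S)-5-bromo-2-[(1R,3R,4R)-3-bromo-4-chloro-4-methylcyclohexyl]-2,6,6-trimethyloxan-3-yl acetate
Conditions: NBS (1.1 equiv), CH2Cl2, 0 °C, NaHCO3
Reagents that add atoms: NBS, O=C1CCC(=O)N1Br (Br)
Why: Bromonium-induced 6-endo etherification: the C8–OH attacks the tertiary C12 anti to the bromonium, so the new ring O–C12 bond is anti to C11–Br and Br ends up equatorial. In the chair-like TS the bulky cyclohexyl group is equatorial (the alternative puts it axial), which fixes C11 as S. The C8 and C9 configurations are untouched.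

---

**Compound list**

1 | (R)-(+)-limonene | CC1=CC[C@@H](CC1)C(C)=C | starting material
2 | (1R,2R,4R)-2-bromo-1-chloro-1-methyl-4-(prop-1-en-2-yl)cyclohexane | CC(=C)[C@@H]1CC[C@@](C)(Cl)[C@H](Br)C1 | intermediate
3 | 1-[(1R,3R,4R)-3-bromo-4-chloro-4-methylcyclohexyl]ethan-1-one | CC(=O)[C@@H]1CC[C@@](C)(Cl)[C@H](Br)C1 | intermediate
4 | 2-diazo-1-[(1R,3R,4R)-3-bromo-4-chloro-4-methylcyclohexyl]ethan-1-one | [N-]=[N+]=CC(=O)[C@@H]1CC[C@@](C)(Cl)[C@H](Br)C1 | intermediate
5 | 2-methylbut-3-en-2-ol | C=CC(C)(C)O | starting material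
6 | 1-[(1R,3R,4R)-3-bromo-4-chloro-4-methylcyclohexyl]-2-[(2-methylbut-3-en-2-yl)oxy]ethan-1-one | C=CC(C)(C)OCC(=O)[C@@H]1CC[C@@](C)(Cl)[C@H](Br)C1 | intermediate
7 | 1-[(1R,3R,4R)-3-bromo-4-chloro-4-methylcyclohexyl]-2-hydroxy-5-methylhex-4-en-1-one (C9 epimers) | CC(C)=CCC(O)C(=O)[C@@H]1CC[C@@](C)(Cl)[C@H](Br)C1 | intermediate
8 | 2-(TBSO) analogue of 7 (C9 epimers) | CC(C)=CCC(O[Si](C)(C)C(C)(C)C)C(=O)[C@@H]1CC[C@@](C)(Cl)[C@H](Br)C1 | intermediate
9 | (2S,3S)-3-(TBSO)-2-[(1R,3R,4R)-3-bromo-4-chloro-4-methylcyclohexyl]-6-methylhept-5-en-2-ol | CC(C)=CC[C@H](O[Si](C)(C)C(C)(C)C)[C@@](C)(O)[C@@H]1CC[C@@](C)(Cl)[C@H](Br)C1 | intermediate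
10 | (2S,3S)-2-[(1R,3R,4R)-3-bromo-4-chloro-4-methylcyclohexyl]-6-methylhept-5-ene-2,3-diol | CC(C)=CC[C@H](O)[C@@](C)(O)[C@@H]1CC[C@@](C)(Cl)[C@H](Br)C1 | intermediate
11 | (2S,3S)-2-[(1R,3R,4R)-3-bromo-4-chloro-4-methylcyclohexyl]-2-hydroxy-6-methylhept-5-en-3-yl acetate | CC(C)=CC[C@H](OC(C)=O)[C@@](C)(O)[C@@H]1CC[C@@](C)(Cl)[C@H](Br)C1 | intermediate
12 | acetylcaespitol | CC(=O)O[C@H]1C[C@H](Br)C(C)(C)O[C@@]1(C)[C@@H]1CC[C@@](C)(Cl)[C@H](Br)C1 | target

---

**Total step count:** 10
**Longest linear sequence:** 10 steps, from **1** to **12**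

**Three steps most likely to fail**
1. **Step 1 (ring bromochlorination).** The required (1R,2R,4R) isomer comes from the face that is disfavoured in trans-diaxial addition, so it may be the minor product, and Markovnikov regiochemistry may be imperfect.
   *Fallback:* Make the bromohydrin, close it to cis-limonene oxide, and open it with HCl at C1. Then oxidise the C2 alcohol (DMP), reduce with L-Selectride to the axial alcohol, and convert it with PPh3/CBr4 (SN2 inversion) to the equatorial bromide.
2. **Step 5 ([2,3]-Wittig).** The hindered reverse-prenyl ether, the base-labile tertiary chloride, a competing [1,2]-shift, and the lack of C9 control (~1:1 epimers) could all lower the yield.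
   *Fallback:* Skip the sigmatropic route. Prenylate the methyl ketone **3** at the methyl carbon (LiHMDS, prenyl bromide), then hydroxylate C9 (KHMDS, achiral Davis oxaziridine) to reach **7**.
3. **Step 7 (Felkin–Anh methyl addition).** The diastereoselectivity may be poor, and the C4-mismatched (8R,9R) isomer may be hard to separate.
   *Fallback:* Add MeMgBr to the free α-hydroxy ketone **7** under chelation control, which gives the anti-diol. Then invert C9 by Mitsunobu reaction with p-nitrobenzoic acid, saponify, and acetylate.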